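**Plan**

- Numbering: the chain runs from the carboxyl carbon C1 (stereocentres C3 and C5) to C9; the furan is O1, C2 (aryl), C3, C4 (chain), C5.
- Cuts, in order: (a) C7=C8, prenyl back to allyl; (b) furan O1–C2 together with chain C5–C6; (c) the sp–sp2 bond that becomes furan C3–C4; (d) the C5=C(alpha) alkene of an enal.
- Enabling feature: stereocentre C5 sits directly on furan C4, and furan C5 carries only H. Ring plus C5 therefore map onto a 2-(arylethynyl)enal whose beta carbon is C5; closing O1–C2 turns that carbon into a cation that an allylsilane can capture.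
- Forward: the C1–C5 chain is grown from monomethyl (R)-3-methylglutarate to an alpha-iodoenal and joined to silylated 2-ethynylhydroquinone. The furan, the only ring made, closes in the gold step, which also installs the allyl group. Metathesis and one global unmasking finish the route.
- Stereochemistry: C3 is bought (chiral pool) and is never enolisable; C5 is created in the gold step under control of a chiral bisphosphine on gold.

Key step: step 9

Assumption: the antipode of the bisphosphine that shields the correct face of the cation cannot be predicted. Whichever one delivers the drawn C5 configuration is taken, once the first experiment shows the sense of induction. DTBM-SEGPHOS = 5,5'-bis[bis(3,5-di-tert-butyl-4-methoxyphenyl)phosphino]-4,4'-bi-1,3-benzodioxole.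

Assumption: commercial monomethyl (R)-3-methylglutarate is taken as enantiomerically pure enough; if not, it would be upgraded by crystallising a salt with a chiral amine.

**Route**

Step 1
Reactants: 1 monomethyl (R)-3-methylglutarate [(3R)-5-methoxy-3-methyl-5-oxopentanoic acid]
Product: 2 methyl (3R)-5-hydroxy-3-methylpentanoate
Conditions: BH3·SMe2 (1.2 equiv), THF, −10 °C → rt; aqueous work-up
Reagents that add atoms: none
Why: Chemoselective borane reduction of a carboxylic acid: the acid reacts through its acyloxyborane far faster than the methyl ester, C3 is untouched, and the hydroxy ester is used at once to forestall lactonisation.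

Step 2
Reactants: 2 methyl (3R)-5-hydroxy-3-methylpentanoate
Product: 3 methyl (3R)-3-methyl-5-oxopentanoate
Conditions: Dess–Martin periodinane, CH2Cl2, 0 °C → rt
Reagents that add atoms: none
Why: Dess–Martin oxidation should stop cleanly at the aldehyde, and C3, being beta to both carbonyl groups, cannot epimerise.

Step 3
Reactants: 3 methyl (3R)-3-methyl-5-oxopentanoate; 4 (triphenylphosphoranylidene)acetaldehyde
Product: 5 methyl (3R,5E)-3-methyl-7-oxohept-5-enoate
Conditions: 4 (1.1 equiv), toluene, 80 °C
Reagents that add atoms: none
Why: Wittig olefination with the stabilised formylmethylene ylide should give the (E)-enal, and only a slight excess of ylide is used to limit a second homologation.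

Step 4
Reactants: 5 methyl (3R,5E)-3-methyl-7-oxohept-5-enoate
Product: 6 methyl (3R,5Z)-6-iodo-3-methyl-7-oxohept-5-enoate
Conditions: I2, DMAP (0.2 equiv), K2CO3, THF/H2O (1:1), rt
Reagents that add atoms: iodine, II
Why: Baylis–Hillman-type alpha-iodination: DMAP adds in conjugate fashion, the enolate is iodinated and E1cB loss of DMAP returns the enal in its favoured Z geometry (chain cis to iodine, trans to formyl).

Step 5
Reactants: 7 2,5-dihydroxybenzaldehyde
Product: 8 2,5-bis(tert-butyldimethylsilyloxy)benzaldehyde
Conditions: TBSCl, imidazole, DMF, rt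
Reagents that add atoms: tert-butyldimethylsilyl chloride, CC(C)(C)[Si](C)(C)Cl
Why: Imidazole-promoted silylation of both phenols is routine, and the bulky silyl ethers later keep the ortho oxygen from adding to the alkyne.

Step 6
Reactants: 8 2,5-bis(tert-butyldimethylsilyloxy)benzaldehyde
Product: 9 2-(2,2-dibromoethenyl)-1,4-bis(tert-butyldimethylsilyloxy)benzene
Conditions: CBr4, PPh3, Zn, CH2Cl2, rt; then 8, 0 °C → rt
Reagents that add atoms: carbon tetrabromide, BrC(Br)(Br)Br
Why: Corey–Fuchs dibromoolefination with the ylide Ph3P=CBr2 runs under neutral conditions that leave aryl silyl ethers intact and avoids a free benzylic alkoxide next to the ortho silyl ether.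

Step 7
Reactants: 9 2-(2,2-dibromoethenyl)-1,4-bis(tert-butyldimethylsilyloxy)benzene
Product: 10 2-ethynyl-1,4-bis(tert-butyldimethylsilyloxy)benzene
Conditions: n-BuLi (2.2 equiv), THF, −78 °C; then H2O
Reagents that add atoms: none
Why: Second stage of the Corey–Fuchs sequence: bromine–lithium exchange, alpha-elimination and a Fritsch–Buttenberg–Wiechell 1,2-shift give the alkyne at a temperature where aryl silyl ethers survive butyllithium.

Step 8
Reactants: 6 methyl (3R,5Z)-6-iodo-3-methyl-7-oxohept-5-enoate; 10 2-ethynyl-1,4-bis(tert-butyldimethylsilyloxy)benzene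
Product: 11 methyl (3R,5E)-8-[2,5-bis(tert-butyldimethylsilyloxy)phenyl]-6-formyl-3-methyloct-5-en-7-ynoate
Conditions: PdCl2(PPh3)2 (3 mol%), CuI (6 mol%), i-Pr2NH, THF, 0 °C → rt, Ar
Reagents that add atoms: none
Why: Sonogashira coupling: alpha-iodoenals add oxidatively to zerovalent palladium already at 0 °C, the hindered amine does not condense with the aldehyde, and the alkyne takes the place of iodine with retention of alkene geometry.

Step 9
Reactants: 11 methyl (3R,5E)-8-[2,5-bis(tert-butyldimethylsilyloxy)phenyl]-6-formyl-3-methyloct-5-en-7-ynoate; 12 allyltrimethylsilane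
Product: 13 methyl (3R,5R)-5-{5-[2,5-bis(tert-butyldimethylsilyloxy)phenyl]furan-3-yl}-3-methyloct-7-enoate
Conditions: DTBM-SEGPHOS(AuCl)2 (2.5 mol%, enantiomer giving (3R,5R)-13), AgOTf (5 mol%), 12 (3 equiv), t-BuOH (1.2 equiv), CH2Cl2, −20 °C → rt
Reagents that add atoms: none
Why: Proposed new method: cationic monovalent gold binds the alkyne of 11, the aldehyde oxygen adds to the aryl-bearing alkyne carbon (5-endo-dig, O1–C2) to give a 3-aurated furan whose exocyclic chain carbon C5 is a furan-stabilised cation (a vinylogous oxocarbenium ion), 12 attacks this carbon through its terminal CH2 with loss of silicon (SE2', Hosomi–Sakurai type, C5–C6), and tert-butanol takes up the silyl group and returns the proton that protodeaurates furan C3. The closest known reaction type is the gold-catalysed cyclisation of 2-(1-alkynyl)-2-alken-1-ones with capture of the same cation by alcohols, indoles or 1,3-dicarbonyls, together with its enantioselective cycloaddition variants run with chiral bisphosphine digold complexes; an allylsilane as the carbon nucleophile and ligand-controlled formation of an acyclic stereocentre are the untested elements. The new C5 stereocentre is set by the catalyst alone: the bulky chiral bisphosphine is carried by the gold on furan C3, next to the planar cation, and should block one of its faces, whereas the C3 methyl centre is too remote to bias the attack. The step needs the aldehyde oxygen, not the ortho aryl oxygen, to add to the alkyne, which the hindered and poorly nucleophilic silyl ether secures, and the electron-rich arene places the developing positive charge on the alkyne carbon that the carbonyl attacks. Capture of the cation by tert-butanol is reversible under the reaction conditions while C–C bond formation is not, so material should drain to 13.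

Step 10
Reactants: 13 methyl (3R,5R)-5-{5-[2,5-bis(tert-butyldimethylsilyloxy)phenyl]furan-3-yl}-3-methyloct-7-enoate
Product: 14 methyl (3R,5S)-5-{5-[2,5-bis(tert-butyldimethylsilyloxy)phenyl]furan-3-yl}-3,8-dimethylnon-7-enoate
Conditions: second-generation Grubbs catalyst (H2IMes)(PCy3)Cl2Ru=CHPh (5 mol%), 2-methylbut-2-ene/CH2Cl2, 40 °C, sealed vessel
Reagents that add atoms: 2-methylbut-2-ene, CC=C(C)C
Why: Olefin cross-metathesis with a large excess of 2-methylbut-2-ene should convert the terminal alkene into the prenyl group with release of propene; no stereocentre is involved, and the C5 descriptor changes from R to S only because the prenyl arm now outranks the C4 methylene.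

Step 11
Reactants: 14 methyl (3R,5S)-5-{5-[2,5-bis(tert-butyldimethylsilyloxy)phenyl]furan-3-yl}-3,8-dimethylnon-7-enoate
Product: 15 (3R,5S)-5-[5-(2,5-dihydroxyphenyl)furan-3-yl]-3,8-dimethylnon-7-enoic acid
Conditions: LiOH·H2O (8 equiv), degassed THF/MeOH/H2O, Ar, 0 °C → rt; then degassed 1 M HCl to pH 3 at 0 °C (Na2S2O4 in the wash)
Reagents that add atoms: lithium hydroxide (its oxygen ends in the carboxyl OH), [Li+].[OH-]
Why: Hydroxide should cleave both aryl silyl ethers by attack at silicon and saponify the methyl ester (BAc2) in one operation, with oxygen excluded because the hydroquinone dianion is easily oxidised and with neither stereocentre enolisable.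

**Compound list**

1 | (3R)-5-methoxy-3-methyl-5-oxopentanoic acid (monomethyl (R)-3-methylglutarate) | COC(=O)C[C@H](C)CC(=O)O | starting material
2 | methyl (3R)-5-hydroxy-3-methylpentanoate | COC(=O)C[C@H](C)CCO | intermediate
3 | methyl (3R)-3-methyl-5-oxopentanoate | COC(=O)C[C@H](C)CC=O | intermediate
4 | (triphenylphosphoranylidene)acetaldehyde | O=CC=P(c1ccccc1)(c1ccccc1)c1ccccc1 | starting material
5 | methyl (3R,5E)-3-methyl-7-oxohept-5-enoate | COC(=O)C[C@H](C)C/C=C/C=O | intermediate
6 | methyl (3R,5Z)-6-iodo-3-methyl-7-oxohept-5-enoate | COC(=O)C[C@H](C)C/C=C(\I)C=O | intermediate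
7 | 2,5-dihydroxybenzaldehyde | O=Cc1cc(O)ccc1O | starting material
8 | 2,5-bis(tert-butyldimethylsilyloxy)benzaldehyde | O=Cc1cc(O[Si](C)(C)C(C)(C)C)ccc1O[Si](C)(C)C(C)(C)C | intermediate
9 | 2-(2,2-dibromoethenyl)-1,4-bis(tert-butyldimethylsilyloxy)benzene | BrC(Br)=Cc1cc(O[Si](C)(C)C(C)(C)C)ccc1O[Si](C)(C)C(C)(C)C | intermediate
10 | 2-ethynyl-1,4-bis(tert-butyldimethylsilyloxy)benzene | C#Cc1cc(O[Si](C)(C)C(C)(C)C)ccc1O[Si](C)(C)C(C)(C)C | intermediate
11 | methyl (3R,5E)-8-[2,5-bis(tert-butyldimethylsilyloxy)phenyl]-6-formyl-3-methyloct-5-en-7-ynoate | COC(=O)C[C@H](C)C/C=C(/C=O)C#Cc1cc(O[Si](C)(C)C(C)(C)C)ccc1O[Si](C)(C)C(C)(C)C | intermediate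
12 | allyltrimethylsilane | C=CC[Si](C)(C)C | starting material
13 | methyl (3R,5R)-5-{5-[2,5-bis(tert-butyldimethylsilyloxy)phenyl]furan-3-yl}-3-methyloct-7-enoate | C=CC[C@H](C[C@@H](C)CC(=O)OC)c1coc(-c2cc(O[Si](C)(C)C(C)(C)C)ccc2O[Si](C)(C)C(C)(C)C)c1 | intermediate
14 | methyl (3R,5S)-5-{5-[2,5-bis(tert-butyldimethylsilyloxy)phenyl]furan-3-yl}-3,8-dimethylnon-7-enoate | CC(C)=CC[C@H](C[C@@H](C)CC(=O)OC)c1coc(-c2cc(O[Si](C)(C)C(C)(C)C)ccc2O[Si](C)(C)C(C)(C)C)c1 | intermediate
15 | (3R,5S)-5-[5-(2,5-dihydroxyphenyl)furan-3-yl]-3,8-dimethylnon-7-enoic acid | CC(C)=CC[C@H](C[C@@H](C)CC(=O)O)c1coc(-c2cc(O)ccc2O)c1 | target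

**Step count**

Total: 11 steps. Longest linear sequence: 8 steps (steps 1–4 and 8–11, from 1). The alkyne branch (steps 5–7) joins at step 8.

**Steps most likely to fail**

1. Step 9. Facial discrimination at the planar cation may be poor, or the weakly nucleophilic allylsilane may not compete with reversible oxygen capture and oligomerisation. The fallback separates ring closure from allylation and uses known reaction types only. It sets out from 11: AuCl3 (2 mol%) and methanol in CH2Cl2 at rt, the established cyclisation–alkoxylation of 2-alkynyl enones, should give methyl (3R)-5-{5-[2,5-bis(tert-butyldimethylsilyloxy)phenyl]furan-3-yl}-5-methoxy-3-methylpentanoate F1 as both C5 epimers. Ionisation of this furylmethyl ether with catalytic TMSOTf in CH2Cl2 at −78 °C in the presence of 12 (Hosomi–Sakurai substitution of an activated ether) should then give 13 together with its C5 epimer, methyl (3R,5S)-5-{5-[2,5-bis(tert-butyldimethylsilyloxy)phenyl]furan-3-yl}-3-methyloct-7-enoate F2. Preparative HPLC would separate the two, and the route resumes at 13.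

2. Step 11. Oxidation of the hydroquinone dianion by traces of oxygen, or base-induced degradation of the electron-rich arylfuran, may erode the last step. The fallback splits the unmasking so that no phenoxide is formed. It sets out from 14: buffered fluoride (TBAF/AcOH, THF, 0 °C) removes both silyl groups to give methyl (3R,5S)-5-[5-(2,5-dihydroxyphenyl)furan-3-yl]-3,8-dimethylnon-7-enoate F3. The methyl ester is then hydrolysed with pig liver esterase in pH 7 phosphate buffer containing a little DMSO under argon, which arrives at 15.

3. Step 3. A second homologation of the product enal by the formyl ylide, or incomplete E selectivity, may lower the throughput. The fallback builds the enal by metathesis and sets out from 3: methylenation with Ph3P=CH2 (from Ph3PCH3Br and KHMDS, THF, −78 °C → rt) gives methyl (3R)-3-methylhex-5-enoate F4. Cross-metathesis of this alkene with excess crotonaldehyde (second-generation Hoveyda–Grubbs catalyst (H2IMes)Cl2Ru=CH(C6H4-2-O-i-Pr), CH2Cl2, 40 °C) should deliver the (E)-enal and so returns to the route at 5.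

Further compounds
F1 | step 9 | methyl (3R)-5-{5-[2,5-bis(tert-butyldimethylsilyloxy)phenyl]furan-3-yl}-5-methoxy-3-methylpentanoate (both C5 epimers) | COC(=O)C[C@H](C)CC(OC)c1coc(-c2cc(O[Si](C)(C)C(C)(C)C)ccc2O[Si](C)(C)C(C)(C)C)c1
F2 | step 9 | methyl (3R,5S)-5-{5-[2,5-bis(tert-butyldimethylsilyloxy)phenyl]furan-3-yl}-3-methyloct-7-enoate | C=CC[C@@H](C[C@@H](C)CC(=O)OC)c1coc(-c2cc(O[Si](C)(C)C(C)(C)C)ccc2O[Si](C)(C)C(C)(C)C)c1
F3 | step 11 | methyl (3R,5S)-5-[5-(2,5-dihydroxyphenyl)furan-3-yl]-3,8-dimethylnon-7-enoate | CC(C)=CC[C@H](C[C@@H](C)CC(=O)OC)c1coc(-c2cc(O)ccc2O)c1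
F4 | step 3 | methyl (3R)-3-methylhex-5-enoate | COC(=O)C[C@H](C)CC=C
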